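**Plan**

- Numbering: C1 is the ester carbon, C2 the methyl-bearing carbon, C3–C6 the ring carbons (C6 quaternary), C7–C14 the chain (C9 ketone, C10 methylidene-bearing, C14 carbinol carbon).
- Cuts, latest first: C10=CH2 (formaldehyde) and C9–C10 (a C9 methyl ester plus a C10–C14 phosphonate), with C1 taken back to CH2OH; the ring C4–C5 bond back to an alkene; then both ring C–O bonds (C3–O and C6–O) together, to O2 and a (3E,5E)-dienol; last C3=C4, to a C1–C3 sulfone and a C4–C9 enal.
- Forward: the C1–C3 sulfone comes from methyl (R)-3-hydroxy-2-methylpropanoate (steps 1–4) and the C4–C9 enal from geranyl acetate (5–10); they are joined to the diene (11–12). The only ring, the 1,2-dioxane, arises in step 13 and is saturated in step 14. The C10–C14 phosphonate (15–17) is joined at C9 (18) and both chain ends are finished (19–22).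
- Enabling feature: the ring oxygens sit on C3 and C6, 1,4 across C4–C5, and the C2 arm on C3 is cis to the C7 chain on C6 with the C6 methyl trans to it. This is the pattern left by suprafacial addition of O2 to the termini of a (3E,5E)-diene.
- Stereochemistry: C2 comes from the chiral pool. The C3/C6 relative configuration comes from the diene geometry (C5=C6 inherited from geranyl acetate, C3=C4 from the olefination). Their absolute sense comes from C2 through hydroxyl-steered facial selection in step 13.

Key step: step 13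

Assumption (chemistry): the two cis-configured cycloadducts of step 13 are taken to be separable by chromatography on silica, and only the isomer drawn as 21 is carried forward.

**Route**

Step 1
Reactants: 1 methyl (R)-3-hydroxy-2-methylpropanoate
Product: 2 methyl (R)-3-[(tert-butyldimethylsilyl)oxy]-2-methylpropanoate
Conditions: t-BuMe2SiCl, imidazole, CH2Cl2, 0 °C → rt
Reagents that add atoms: tert-butyldimethylsilyl chloride, CC(C)(C)[Si](C)(C)Cl
Why: Imidazole-promoted silylation of a primary alcohol is routine and leaves the C2 stereocentre untouched.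

Step 2
Reactants: 2 methyl (R)-3-[(tert-butyldimethylsilyl)oxy]-2-methylpropanoate
Product: 4 (S)-3-[(tert-butyldimethylsilyl)oxy]-2-methylpropan-1-ol, via aldehyde 3 (not isolated)
Conditions: i-Bu2AlH (2.3 equiv), CH2Cl2, −78 → 0 °C; aq. KNaC4H4O6 work-up
Reagents that add atoms: none
Why: Hydride reduction of the ester runs through the aldehyde, which is reduced at once, so the epimerisable aldehyde is never handled and the silyl ether is inert.

Step 3
Reactants: 4 (S)-3-[(tert-butyldimethylsilyl)oxy]-2-methylpropan-1-ol and 5 1-phenyl-1H-tetrazole-5-thiol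
Product: 6 5-{[(R)-3-[(tert-butyldimethylsilyl)oxy]-2-methylpropyl]sulfanyl}-1-phenyl-1H-tetrazole
Conditions: PPh3, diisopropyl azodicarboxylate, THF, 0 °C → rt
Reagents that add atoms: none
Why: Mitsunobu thioetherification, in which the acidic tetrazole thiol displaces the activated primary hydroxyl by SN2 at a carbon that is not stereogenic.

Step 4
Reactants: 6 5-{[(R)-3-[(tert-butyldimethylsilyl)oxy]-2-methylpropyl]sulfanyl}-1-phenyl-1H-tetrazole
Product: 8 5-{[(R)-3-[(tert-butyldimethylsilyl)oxy]-2-methylpropyl]sulfonyl}-1-phenyl-1H-tetrazole, via sulfoxide 7 (not isolated)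
Conditions: 30% aq. H2O2, (NH4)6Mo7O24·4H2O (cat.), EtOH, 0 °C → rt
Reagents that add atoms: hydrogen peroxide, OO
Why: Molybdate-catalysed peroxide oxidation takes the sulfide through the sulfoxide to the sulfone under conditions that a primary TBS ether tolerates.

Step 5
Reactants: 9 geranyl acetate
Product: 10 (E)-5-(3,3-dimethyloxiran-2-yl)-3-methylpent-2-en-1-yl acetate (racemic at the oxirane carbon)
Conditions: 3-ClC6H4CO3H, CH2Cl2, 0 °C
Reagents that add atoms: 3-chloroperbenzoic acid, OOC(=O)c1cccc(Cl)c1
Why: Prilezhaev epoxidation selects the electron-rich 6,7-alkene because the 2,3-alkene is deactivated by the allylic acetate, and the E geometry of the remaining alkene is unchanged.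

Step 6
Reactants: 10 (E)-5-(3,3-dimethyloxiran-2-yl)-3-methylpent-2-en-1-yl acetate
Product: 12 (E)-3-methyl-6-oxohex-2-en-1-yl acetate, via diol 11 (not isolated)
Conditions: H5IO6, THF/H2O, 0 °C
Reagents that add atoms: none
Why: Aqueous periodic acid opens the epoxide to the vicinal diol and cleaves it (Malaprade glycol cleavage) to the aldehyde and acetone, while the allylic acetate and the trisubstituted alkene are left alone.

Step 7
Reactants: 12 (E)-3-methyl-6-oxohex-2-en-1-yl acetate
Product: 13 (E)-6-acetoxy-4-methylhex-4-enoic acid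
Conditions: NaClO2, NaH2PO4, 2-methylbut-2-ene, t-BuOH/H2O, 0 °C → rt
Reagents that add atoms: sodium chlorite, [Na+].[O-]Cl=O
Why: Pinnick oxidation converts the aldehyde to the acid, and the alkene scavenger removes hypochlorous acid so that the trisubstituted alkene is spared.

Step 8
Reactants: 13 (E)-6-acetoxy-4-methylhex-4-enoic acid
Product: 15 methyl (E)-6-acetoxy-4-methylhex-4-enoate, via potassium carboxylate 14 (not isolated)
Conditions: K2CO3, MeI, DMF, rt
Reagents that add atoms: iodomethane, CI
Why: O-Alkylation of the carboxylate with iodomethane gives the methyl ester without disturbing the acetate under anhydrous conditions.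

Step 9
Reactants: 15 methyl (E)-6-acetoxy-4-methylhex-4-enoate
Product: 16 methyl (E)-6-hydroxy-4-methylhex-4-enoate
Conditions: K2CO3 (cat.), MeOH, 0 °C
Reagents that add atoms: none
Why: Carbonate-catalysed transesterification in methanol removes the acetate as methyl acetate, and exchange at the methyl ester is degenerate.

Step 10
Reactants: 16 methyl (E)-6-hydroxy-4-methylhex-4-enoate
Product: 17 methyl (E)-4-methyl-6-oxohex-4-enoate
Conditions: MnO2, CH2Cl2, rt
Reagents that add atoms: none
Why: Activated MnO2 oxidises the allylic alcohol selectively to the conjugated aldehyde without over-oxidation and without loss of the E geometry.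

Step 11
Reactants: 8 5-{[(R)-3-[(tert-butyldimethylsilyl)oxy]-2-methylpropyl]sulfonyl}-1-phenyl-1H-tetrazole and 17 methyl (E)-4-methyl-6-oxohex-4-enoate
Product: 19 methyl (4E,6E,8S)-9-[(tert-butyldimethylsilyl)oxy]-4,8-dimethylnona-4,6-dienoate, via potassium sulfonyl carbanion 18 (not isolated)
Conditions: KN(SiMe3)2, DME, −78 °C, 30 min; then 17, −78 °C → rt
Reagents that add atoms: none
Why: Julia–Kocienski olefination, in which the pre-formed sulfonyl carbanion adds to the enal and the adduct collapses by Smiles rearrangement with loss of SO2 to the C3=C4 alkene; E selectivity is typical for β-branched alkyl phenyltetrazolyl sulfones with a potassium base in DME, and the C2 centre, β to sulfur, is not acidic.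

Step 12
Reactants: 19 methyl (4E,6E,8S)-9-[(tert-butyldimethylsilyl)oxy]-4,8-dimethylnona-4,6-dienoate
Product: 20 methyl (4E,6E,8S)-9-hydroxy-4,8-dimethylnona-4,6-dienoate
Conditions: HF·pyridine, pyridine, THF, 0 °C → rt
Reagents that add atoms: none
Why: Buffered fluoride cleaves the primary silyl ether and frees the hydroxyl needed in step 13 without touching the ester or isomerising the diene.

Step 13
Reactants: 20 methyl (4E,6E,8S)-9-hydroxy-4,8-dimethylnona-4,6-dienoate
Product: 21 methyl 3-[(3S,6S)-6-[(2R)-1-hydroxypropan-2-yl]-3-methyl-3,6-dihydro-1,2-dioxin-3-yl]propanoate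
Conditions: O2 (1 atm), 5,10,15,20-tetraphenylporphyrin (cat.), visible light, CH2Cl2, 0 °C; chromatography without base
Reagents that add atoms: dioxygen (reacting as singlet oxygen), O=O
Why: Energy transfer from the photoexcited porphyrin turns triplet into singlet oxygen, which adds across C3 and C6 of the s-cis diene in a concerted suprafacial [4+2] cycloaddition; the closest known reaction type is the hetero-Diels–Alder addition of singlet oxygen to acyclic (E,E)-1,3-dienes, which gives 3,6-dihydro-1,2-dioxines. The six-membered peroxide ring closes in [4+2] mode, both C–O bonds forming at the diene termini in one pericyclic event and the C4=C5 alkene appearing between them. The relative configuration of the new stereocentres C3 and C6 is fixed by the (3E,5E) geometry: the outward groups (the C2 arm on C3, the C7 chain on C6) finish cis and the inward C6 methyl finishes trans to the C2 arm. Their absolute sense is controlled by the existing C2 stereocentre: with C2–H in the diene plane, the CH2OH arm and the methyl lie on opposite faces, and hydrogen bonding of the free hydroxyl to the approaching oxygen in an aprotic, weakly polar solvent should favour attack syn to CH2OH, the face that leads to 21. The step needs periselectivity over the Schenck ene reaction at the C6 methyl and C7 methylene, and facial selectivity; the first is supported by the E,E diene (only one inward substituent in the s-cis form) and an aprotic medium, the second by the free hydroxyl, and only a moderate facial bias is expected. The minor cis diastereomer and any ene hydroperoxides are to be removed by chromatography without base, because the product is prone to Kornblum–DeLaMare fragmentation.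

Step 14
Reactants: 21 methyl 3-[(3S,6S)-6-[(2R)-1-hydroxypropan-2-yl]-3-methyl-3,6-dihydro-1,2-dioxin-3-yl]propanoate
Product: 22 methyl 3-[(3R,6S)-6-[(2R)-1-hydroxypropan-2-yl]-3-methyl-1,2-dioxan-3-yl]propanoate
Conditions: KO2CN=NCO2K (excess), AcOH, MeOH/CH2Cl2, 0 °C → rt
Reagents that add atoms: none
Why: Diimide generated in the acidic medium transfers two hydrogens to the ring alkene in a concerted cyclic step and, unlike catalytic hydrogenation, leaves the O–O bond intact; no stereocentre is formed and no base is present.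

Step 15
Reactants: 23 ethyl 5-bromopentanoate
Product: 25 6-bromo-2-methylhexan-2-ol, via bromo ketone 24 (not isolated)
Conditions: MeMgBr (2.3 equiv), THF, −20 → 0 °C; aq. NH4Cl
Reagents that add atoms: methylmagnesium bromide, C[Mg]Br
Why: Double Grignard addition to the ester gives the tertiary alcohol through the methyl ketone, and at or below 0 °C the magnesium alkoxide should not displace the remote bromide.

Step 16
Reactants: 25 6-bromo-2-methylhexan-2-ol
Product: 26 [(6-bromo-2-methylhexan-2-yl)oxy]triethylsilane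
Conditions: Et3SiOSO2CF3, 2,6-lutidine, CH2Cl2, −78 → 0 °C
Reagents that add atoms: triethylsilyl trifluoromethanesulfonate, CC[Si](CC)(CC)OS(=O)(=O)C(F)(F)F
Why: The hindered tertiary alcohol is silylated by the reactive silyl triflate with a non-nucleophilic base, which leaves the primary bromide alone.

Step 17
Reactants: 26 [(6-bromo-2-methylhexan-2-yl)oxy]triethylsilane
Product: 27 diethyl {5-methyl-5-[(triethylsilyl)oxy]hexyl}phosphonate
Conditions: P(OEt)3 (neat, excess), 150 °C
Reagents that add atoms: triethyl phosphite, CCOP(OCC)OCC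
Why: Michaelis–Arbuzov reaction of a primary bromide with neat triethyl phosphite gives the phosphonate while volatile bromoethane distils off, and a tertiary silyl ether is thermally inert under these neutral conditions.

Step 18
Reactants: 22 methyl 3-[(3R,6S)-6-[(2R)-1-hydroxypropan-2-yl]-3-methyl-1,2-dioxan-3-yl]propanoate and 27 diethyl {5-methyl-5-[(triethylsilyl)oxy]hexyl}phosphonate
Product: 29 diethyl {1-[(3R,6S)-6-[(2R)-1-hydroxypropan-2-yl]-3-methyl-1,2-dioxan-3-yl]-8-methyl-3-oxo-8-[(triethylsilyl)oxy]nonan-4-yl}phosphonate (both C10 epimers), via lithiated phosphonate 28 (not isolated)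
Conditions: 27 (3.5 equiv), n-BuLi (3.4 equiv), THF, −78 °C; then 22, −78 → −30 °C; aq. NH4Cl
Reagents that add atoms: none
Why: Claisen-type acylation of the α-lithiated phosphonate by the C9 methyl ester forms the C9–C10 bond, the excess carbanion covering the hydroxyl proton and the acidic product; a phosphonate-stabilised carbanion at low temperature is expected to add to the ester faster than it attacks the hindered dialkyl peroxide, and the new C10 centre is of no consequence because it becomes sp2 in step 19.

Step 19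
Reactants: 29 diethyl {1-[(3R,6S)-6-[(2R)-1-hydroxypropan-2-yl]-3-methyl-1,2-dioxan-3-yl]-8-methyl-3-oxo-8-[(triethylsilyl)oxy]nonan-4-yl}phosphonate
Product: 31 1-[(3R,6S)-6-[(2R)-1-hydroxypropan-2-yl]-3-methyl-1,2-dioxan-3-yl]-8-methyl-4-methylidene-8-[(triethylsilyl)oxy]nonan-3-one, via potassium enolate 30 (not isolated)
Conditions: K2CO3, 37% aq. HCHO, THF, 0 °C → rt
Reagents that add atoms: formaldehyde, C=O
Why: Horner–Wadsworth–Emmons methylenation, in which the carbonate-generated ketophosphonate anion adds to formaldehyde and expels diethyl phosphate to give the 1,1-disubstituted enone; the base is mild enough for the peroxide, and the step is placed before C1 becomes a base-sensitive β-peroxy ester.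

Step 20
Reactants: 31 1-[(3R,6S)-6-[(2R)-1-hydroxypropan-2-yl]-3-methyl-1,2-dioxan-3-yl]-8-methyl-4-methylidene-8-[(triethylsilyl)oxy]nonan-3-one
Product: 33 (2S)-2-[(3S,6R)-6-methyl-6-{8-methyl-4-methylidene-3-oxo-8-[(triethylsilyl)oxy]nonyl}-1,2-dioxan-3-yl]propanoic acid, via aldehyde 32 (not isolated)
Conditions: PhI(OAc)2 (2.5 equiv), 2,2,6,6-tetramethylpiperidin-1-oxyl (cat.), MeCN/H2O (pH 7 phosphate buffer), 0 °C → rt
Reagents that add atoms: water, O
Why: The oxoammonium species formed from the nitroxyl and PhI(OAc)2 oxidises only the primary alcohol, through the aldehyde and its hydrate, to the acid in a near-neutral medium that should spare the peroxide, the enone and the tertiary silyl ether and give C2 little chance to epimerise.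

Step 21
Reactants: 33 (2S)-2-[(3S,6R)-6-methyl-6-{8-methyl-4-methylidene-3-oxo-8-[(triethylsilyl)oxy]nonyl}-1,2-dioxan-3-yl]propanoic acid
Product: 35 methyl (2S)-2-[(3S,6R)-6-methyl-6-{8-methyl-4-methylidene-3-oxo-8-[(triethylsilyl)oxy]nonyl}-1,2-dioxan-3-yl]propanoate, via potassium carboxylate 34 (not isolated)
Conditions: KHCO3, MeI, DMF, rt
Reagents that add atoms: iodomethane, CI
Why: O-Methylation of the carboxylate with a hydrogen carbonate base gives the methyl ester without exposing the β-peroxy ester to a base strong enough for elimination or the enone to a diazoalkane.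

Step 22
Reactants: 35 methyl (2S)-2-[(3S,6R)-6-methyl-6-{8-methyl-4-methylidene-3-oxo-8-[(triethylsilyl)oxy]nonyl}-1,2-dioxan-3-yl]propanoate
Product: 36 aikupikoxide D, methyl (2S)-2-[(3S,6R)-6-(8-hydroxy-8-methyl-4-methylidene-3-oxononyl)-6-methyl-1,2-dioxan-3-yl]propanoate
Conditions: HF·pyridine, pyridine, THF, 0 °C
Reagents that add atoms: none
Why: Buffered fluoride removes the tertiary triethylsilyl ether without affecting the peroxide, the enone or the ester, releasing the C14 alcohol of the target.

**Compound list**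

1 | methyl (R)-3-hydroxy-2-methylpropanoate | C[C@H](CO)C(=O)OC | starting material
2 | methyl (R)-3-[(tert-butyldimethylsilyl)oxy]-2-methylpropanoate | C[C@H](CO[Si](C)(C)C(C)(C)C)C(=O)OC | intermediate
3 | (R)-3-[(tert-butyldimethylsilyl)oxy]-2-methylpropanal | C[C@H](CO[Si](C)(C)C(C)(C)C)C=O | intermediate (not isolated)
4 | (S)-3-[(tert-butyldimethylsilyl)oxy]-2-methylpropan-1-ol | C[C@H](CO[Si](C)(C)C(C)(C)C)CO | intermediate
5 | 1-phenyl-1H-tetrazole-5-thiol | Sc1nnnn1-c1ccccc1 | starting material
6 | 5-{[(R)-3-[(tert-butyldimethylsilyl)oxy]-2-methylpropyl]sulfanyl}-1-phenyl-1H-tetrazole | C[C@H](CO[Si](C)(C)C(C)(C)C)CSc1nnnn1-c1ccccc1 | intermediate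
7 | 5-{[(R)-3-[(tert-butyldimethylsilyl)oxy]-2-methylpropyl]sulfinyl}-1-phenyl-1H-tetrazole (both configurations at sulfur) | C[C@H](CO[Si](C)(C)C(C)(C)C)CS(=O)c1nnnn1-c1ccccc1 | intermediate (not isolated)
8 | 5-{[(R)-3-[(tert-butyldimethylsilyl)oxy]-2-methylpropyl]sulfonyl}-1-phenyl-1H-tetrazole | C[C@H](CO[Si](C)(C)C(C)(C)C)CS(=O)(=O)c1nnnn1-c1ccccc1 | intermediate
9 | geranyl acetate, (E)-3,7-dimethylocta-2,6-dien-1-yl acetate | CC(C)=CCC/C(C)=C/COC(C)=O | starting material
10 | (E)-5-(3,3-dimethyloxiran-2-yl)-3-methylpent-2-en-1-yl acetate (racemic at the oxirane carbon) | CC1(C)OC1CC/C(C)=C/COC(C)=O | intermediate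
11 | (E)-6,7-dihydroxy-3,7-dimethyloct-2-en-1-yl acetate (racemic) | CC(C)(O)C(O)CC/C(C)=C/COC(C)=O | intermediate (not isolated)
12 | (E)-3-methyl-6-oxohex-2-en-1-yl acetate | O=CCC/C(C)=C/COC(C)=O | intermediate
13 | (E)-6-acetoxy-4-methylhex-4-enoic acid | OC(=O)CC/C(C)=C/COC(C)=O | intermediate
14 | potassium (E)-6-acetoxy-4-methylhex-4-enoate | [K+].[O-]C(=O)CC/C(C)=C/COC(C)=O | intermediate (not isolated)
15 | methyl (E)-6-acetoxy-4-methylhex-4-enoate | COC(=O)CC/C(C)=C/COC(C)=O | intermediate
16 | methyl (E)-6-hydroxy-4-methylhex-4-enoate | COC(=O)CC/C(C)=C/CO | intermediate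
17 | methyl (E)-4-methyl-6-oxohex-4-enoate | COC(=O)CC/C(C)=C/C=O | intermediate
18 | potassium salt of the α-sulfonyl carbanion of 8 | C[C@H](CO[Si](C)(C)C(C)(C)C)[CH-]S(=O)(=O)c1nnnn1-c1ccccc1.[K+] | intermediate (not isolated)
19 | methyl (4E,6E,8S)-9-[(tert-butyldimethylsilyl)oxy]-4,8-dimethylnona-4,6-dienoate | COC(=O)CC/C(C)=C/C=C/[C@H](C)CO[Si](C)(C)C(C)(C)C | intermediate
20 | methyl (4E,6E,8S)-9-hydroxy-4,8-dimethylnona-4,6-dienoate | COC(=O)CC/C(C)=C/C=C/[C@H](C)CO | intermediate (key-step precursor)
21 | methyl 3-[(3S,6S)-6-[(2R)-1-hydroxypropan-2-yl]-3-methyl-3,6-dihydro-1,2-dioxin-3-yl]propanoate | COC(=O)CC[C@@]1(C)C=C[C@@H]([C@H](C)CO)OO1 | intermediate (key-step product)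
22 | methyl 3-[(3R,6S)-6-[(2R)-1-hydroxypropan-2-yl]-3-methyl-1,2-dioxan-3-yl]propanoate | COC(=O)CC[C@@]1(C)CC[C@@H]([C@H](C)CO)OO1 | intermediate
23 | ethyl 5-bromopentanoate | CCOC(=O)CCCCBr | starting material
24 | 6-bromohexan-2-one | CC(=O)CCCCBr | intermediate (not isolated)
25 | 6-bromo-2-methylhexan-2-ol | CC(C)(O)CCCCBr | intermediate
26 | [(6-bromo-2-methylhexan-2-yl)oxy]triethylsilane | CC[Si](CC)(CC)OC(C)(C)CCCCBr | intermediate
27 | diethyl {5-methyl-5-[(triethylsilyl)oxy]hexyl}phosphonate | CCOP(=O)(OCC)CCCCC(C)(C)O[Si](CC)(CC)CC | intermediate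
28 | lithium salt of the α-phosphonyl carbanion of 27 | CCOP(=O)(OCC)[CH-]CCCC(C)(C)O[Si](CC)(CC)CC.[Li+] | intermediate (not isolated)
29 | diethyl {1-[(3R,6S)-6-[(2R)-1-hydroxypropan-2-yl]-3-methyl-1,2-dioxan-3-yl]-8-methyl-3-oxo-8-[(triethylsilyl)oxy]nonan-4-yl}phosphonate (both C10 epimers) | CCOP(=O)(OCC)C(CCCC(C)(C)O[Si](CC)(CC)CC)C(=O)CC[C@@]1(C)CC[C@@H]([C@H](C)CO)OO1 | intermediate
30 | potassium enolate of 29 | CCOP(=O)(OCC)[C-](CCCC(C)(C)O[Si](CC)(CC)CC)C(=O)CC[C@@]1(C)CC[C@@H]([C@H](C)CO)OO1.[K+] | intermediate (not isolated)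
31 | 1-[(3R,6S)-6-[(2R)-1-hydroxypropan-2-yl]-3-methyl-1,2-dioxan-3-yl]-8-methyl-4-methylidene-8-[(triethylsilyl)oxy]nonan-3-one | C=C(CCCC(C)(C)O[Si](CC)(CC)CC)C(=O)CC[C@@]1(C)CC[C@@H]([C@H](C)CO)OO1 | intermediate
32 | (2S)-2-[(3S,6R)-6-methyl-6-{8-methyl-4-methylidene-3-oxo-8-[(triethylsilyl)oxy]nonyl}-1,2-dioxan-3-yl]propanal | C=C(CCCC(C)(C)O[Si](CC)(CC)CC)C(=O)CC[C@@]1(C)CC[C@@H]([C@H](C)C=O)OO1 | intermediate (not isolated)
33 | (2S)-2-[(3S,6R)-6-methyl-6-{8-methyl-4-methylidene-3-oxo-8-[(triethylsilyl)oxy]nonyl}-1,2-dioxan-3-yl]propanoic acid | C=C(CCCC(C)(C)O[Si](CC)(CC)CC)C(=O)CC[C@@]1(C)CC[C@@H]([C@H](C)C(=O)O)OO1 | intermediate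
34 | potassium salt of 33 | C=C(CCCC(C)(C)O[Si](CC)(CC)CC)C(=O)CC[C@@]1(C)CC[C@@H]([C@H](C)C(=O)[O-])OO1.[K+] | intermediate (not isolated)
35 | methyl (2S)-2-[(3S,6R)-6-methyl-6-{8-methyl-4-methylidene-3-oxo-8-[(triethylsilyl)oxy]nonyl}-1,2-dioxan-3-yl]propanoate | C=C(CCCC(C)(C)O[Si](CC)(CC)CC)C(=O)CC[C@@]1(C)CC[C@@H]([C@H](C)C(=O)OC)OO1 | intermediate
36 | aikupikoxide D, methyl (2S)-2-[(3S,6R)-6-(8-hydroxy-8-methyl-4-methylidene-3-oxononyl)-6-methyl-1,2-dioxan-3-yl]propanoate | C=C(CCCC(C)(C)O)C(=O)CC[C@@]1(C)CC[C@@H]([C@H](C)C(=O)OC)OO1 | target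

**Step count**

Total: 22 steps. Longest linear sequence: 15 steps (5–14 and 18–22, from geranyl acetate).

**Steps most likely to fail**

1. Step 13. The Schenck ene reaction may outrun the cycloaddition, because the s-cis conformer needed for ring closure carries the C6 methyl inward, and the facial bias exerted by C2 may be small. As a fallback, the same two C–O bonds would be made without singlet oxygen, by aminium-salt-initiated cation-radical chain oxygenation with ground-state O2. The fallback sets out from silyl ether 19, since a free hydroxyl could trap the diene radical cation. O2 and catalytic tris(4-bromophenyl)aminium hexachloroantimonate, (4-BrC6H4)3N SbCl6, in CH2Cl2 at −78 °C should give the silyl-protected cycloadduct methyl 3-[(3S,6S)-6-[(2R)-1-[(tert-butyldimethylsilyl)oxy]propan-2-yl]-3-methyl-3,6-dihydro-1,2-dioxin-3-yl]propanoate F1. HF·pyridine in THF at 0 °C should then free the alcohol and return to the route at 21. No singlet oxygen is formed, so the ene pathway is closed. The facial outcome would then rest on the steric difference between the methyl and the silyloxymethyl arm and would have to be established on this compound.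

2. Step 18. The phosphonate carbanion may attack the O–O bond, or the basic medium may fragment the peroxide, before acylation at C9 is complete. As a fallback, the C9–C10 bond would be formed before the peroxide exists. The fallback sets out from dienol 20, which is acylated with excess lithiated phosphonate 28 (THF, −78 → 0 °C) to give the dienol ketophosphonate diethyl [(10E,12E,14S)-15-hydroxy-2,10,14-trimethyl-7-oxo-2-[(triethylsilyl)oxy]pentadeca-10,12-dien-6-yl]phosphonate F2. Sensitised photooxygenation under the conditions of step 13 should give the dihydrodioxine ketophosphonate diethyl {1-[(3S,6S)-6-[(2R)-1-hydroxypropan-2-yl]-3-methyl-3,6-dihydro-1,2-dioxin-3-yl]-8-methyl-3-oxo-8-[(triethylsilyl)oxy]nonan-4-yl}phosphonate F3. Diimide reduction as in step 14 returns to the route at 29. The cost is that the cycloadducts are handled as pairs of C10 epimers, so the facial diastereomers would best be separated after step 19.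

3. Step 20. Water, acetate or the hydroxylamine form of the nitroxyl catalyst may add to the exo-methylene ketone, or the enone may oligomerise, during the aqueous oxidation. As a fallback, C1 would be oxidised before the enone exists. The fallback sets out from ketophosphonate 29. The same oxidation should give the ketophosphonate acid (2S)-2-[(3S,6R)-6-{4-(diethoxyphosphoryl)-8-methyl-3-oxo-8-[(triethylsilyl)oxy]nonyl}-6-methyl-1,2-dioxan-3-yl]propanoic acid F5 by way of the ketophosphonate aldehyde diethyl {8-methyl-1-[(3R,6S)-3-methyl-6-[(2S)-1-oxopropan-2-yl]-1,2-dioxan-3-yl]-3-oxo-8-[(triethylsilyl)oxy]nonan-4-yl}phosphonate F4, which is not isolated. Me3SiCHN2 in MeOH/toluene at 0 °C should give the ketophosphonate ester methyl (2S)-2-[(3S,6R)-6-{4-(diethoxyphosphoryl)-8-methyl-3-oxo-8-[(triethylsilyl)oxy]nonyl}-6-methyl-1,2-dioxan-3-yl]propanoate F6. K2CO3 and aq. HCHO in THF at 0 °C, through the potassium enolate of that ester F7 (not isolated), should give the enone ester 35, where the route is rejoined. This order exposes the β-peroxy ester briefly to carbonate, which is why it is held in reserve.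

**Further compounds**

F1 | step 13 | methyl 3-[(3S,6S)-6-[(2R)-1-[(tert-butyldimethylsilyl)oxy]propan-2-yl]-3-methyl-3,6-dihydro-1,2-dioxin-3-yl]propanoate | COC(=O)CC[C@@]1(C)C=C[C@@H]([C@H](C)CO[Si](C)(C)C(C)(C)C)OO1
F2 | step 18 | diethyl [(10E,12E,14S)-15-hydroxy-2,10,14-trimethyl-7-oxo-2-[(triethylsilyl)oxy]pentadeca-10,12-dien-6-yl]phosphonate (both epimers at the phosphorus-bearing carbon) | CCOP(=O)(OCC)C(CCCC(C)(C)O[Si](CC)(CC)CC)C(=O)CC/C(C)=C/C=C/[C@H](C)CO
F3 | step 18 | diethyl {1-[(3S,6S)-6-[(2R)-1-hydroxypropan-2-yl]-3-methyl-3,6-dihydro-1,2-dioxin-3-yl]-8-methyl-3-oxo-8-[(triethylsilyl)oxy]nonan-4-yl}phosphonate (both epimers at the phosphorus-bearing carbon) | CCOP(=O)(OCC)C(CCCC(C)(C)O[Si](CC)(CC)CC)C(=O)CC[C@@]1(C)C=C[C@@H]([C@H](C)CO)OO1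
F4 | step 20 | diethyl {8-methyl-1-[(3R,6S)-3-methyl-6-[(2S)-1-oxopropan-2-yl]-1,2-dioxan-3-yl]-3-oxo-8-[(triethylsilyl)oxy]nonan-4-yl}phosphonate | CCOP(=O)(OCC)C(CCCC(C)(C)O[Si](CC)(CC)CC)C(=O)CC[C@@]1(C)CC[C@@H]([C@H](C)C=O)OO1
F5 | step 20 | (2S)-2-[(3S,6R)-6-{4-(diethoxyphosphoryl)-8-methyl-3-oxo-8-[(triethylsilyl)oxy]nonyl}-6-methyl-1,2-dioxan-3-yl]propanoic acid | CCOP(=O)(OCC)C(CCCC(C)(C)O[Si](CC)(CC)CC)C(=O)CC[C@@]1(C)CC[C@@H]([C@H](C)C(=O)O)OO1
F6 | step 20 | methyl (2S)-2-[(3S,6R)-6-{4-(diethoxyphosphoryl)-8-methyl-3-oxo-8-[(triethylsilyl)oxy]nonyl}-6-methyl-1,2-dioxan-3-yl]propanoate | CCOP(=O)(OCC)C(CCCC(C)(C)O[Si](CC)(CC)CC)C(=O)CC[C@@]1(C)CC[C@@H]([C@H](C)C(=O)OC)OO1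
F7 | step 20 | potassium enolate of F6 | CCOP(=O)(OCC)[C-](CCCC(C)(C)O[Si](CC)(CC)CC)C(=O)CC[C@@]1(C)CC[C@@H]([C@H](C)C(=O)OC)OO1.[K+]
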